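**Strategy.** Labdane numbering is used. Ring A (C1–C5, C10) is opened as a [3+3] problem: the C3 oxygen lies between C2 and C4, so C2–C3–C4 with C19 is methyl acetoacetate, used as its α,γ-dianion, and C1 and C5 become two electrophilic carbons on a ring B cyclohexene, a formyl group on C10 and an allylic acetate at C5, both set by one Diels–Alder reaction. In one flask the γ-carbon adds to the aldehyde (C1–C2), zerovalent palladium then ionises the acetate and the α-carbon closes the cis-fused ring at C5 (C4–C5), and acid dehydrates the aldol. The β-keto ester later delivers the C4 bis(hydroxymethyl) group and the C3 alcohol.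

Key step: step 3

Remark: read from its SMILES, the target has H5, the C10 methyl, the C9 side chain and the C3 hydroxyl on one face, so rings A and B are cis-fused; it is (3R,5R,9R,10S) in labdane numbering.
Remark: diene 4 is used as the commercial E/Z mixture, of which only the E isomer reacts.
Assumption: the (S)-configured boron catalyst of step 2 is taken to shield the enal face that leads to 5; its antipode is used if the sense proves opposite.
Assumption: C4 in 8–12 is drawn in one expected configuration; it is of no consequence and is no stereocentre from 13 on.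

**Route**

Step 1
Reactants: 1 3-(benzyloxy)propanal; 2 2-(triphenylphosphoranylidene)propanal
Product: 3 (2E)-5-(benzyloxy)-2-methylpent-2-enal
Conditions: PhMe, 90 °C
Reagents that add atoms: none
Why: Wittig olefination with a formyl-stabilised ylide, which should give the E-trisubstituted enal.

Step 2
Reactants: 3 (2E)-5-(benzyloxy)-2-methylpent-2-enal; 4 (1E)-buta-1,3-dien-1-yl acetate
Product: 5 (1R,5S,6S)-5-[2-(benzyloxy)ethyl]-6-formyl-6-methylcyclohex-2-en-1-yl acetate
Conditions: (S)-1-(2-methylphenyl)-3,3-diphenyl-tetrahydro-1H,3H-pyrrolo[1,2-c][1,3,2]oxazaborole·HNTf2 (10 mol %), CH2Cl2, −78 → −30 °C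
Reagents that add atoms: none
Why: Lewis-acid-catalysed Diels–Alder reaction in which the ortho rule joins the acetoxy-bearing diene terminus to the formyl-bearing carbon, the E-alkene puts the side chain cis to the methyl group (C9, C10), the endo transition state puts acetoxy cis to formyl (C5), and the chiral boron Lewis acid shields one enal face to fix the absolute configuration.

Step 3
Reactants: 5 (1R,5S,6S)-5-[2-(benzyloxy)ethyl]-6-formyl-6-methylcyclohex-2-en-1-yl acetate; 6 methyl 3-oxobutanoate
Product: 9 methyl 5-[2-(benzyloxy)ethyl]-4a-methyl-2-oxo-1,2,4a,5,6,8a-hexahydronaphthalene-1-carboxylate (cis-fused), via aldol adduct 7 (not isolated), via cyclised aldol 8 (not isolated)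
Conditions: 6, NaH then n-BuLi, THF, 0 °C; 5, −78 °C; Pd(PPh3)4 (5 mol %), −78 → 25 °C; then 2 M HCl, 45 °C
Reagents that add atoms: none
Why: The γ-carbanion of the acetoacetate dianion adds to the aldehyde (aldol addition, C1–C2) and leaves the stabilised β-keto ester enolate untouched. Zerovalent palladium then ionises the allylic acetate with inversion and the enolate carbon attacks the near allyl terminus from the face opposite the metal (Tsuji–Trost allylic alkylation, C4–C5), a 6-exo closure that is preferred over the eight-membered ring through C7; acid finally dehydrates the β-hydroxy ketone to the ring A enone. The closest known reaction types are the acetoacetate dianion aldol addition, the intramolecular palladium-catalysed allylic alkylation of β-keto esters and the aldol dehydration. The new stereocentre C5 is fixed by double inversion: C4 enters on the face that carried the acetate, which is the face of C1, so the ring fusion is cis with H5 syn to the C10 methyl; C4 stays epimerisable. The step needs attack of the dianion at the aldehyde and not at the acetate, and C- and not O-alkylation of the enolate; the first rests on the reactivity gap at −78 °C, the second on the reversibility of O-allylation under palladium. Acetyl shuttling between O5 and the C1 alkoxide is tolerated because only the allylic acetate is consumed.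

Step 4
Reactants: 9 methyl 5-[2-(benzyloxy)ethyl]-4a-methyl-2-oxo-1,2,4a,5,6,8a-hexahydronaphthalene-1-carboxylate
Product: 10 methyl 5-[2-(benzyloxy)ethyl]-1-(hydroxymethyl)-4a-methyl-2-oxo-1,2,4a,5,6,8a-hexahydronaphthalene-1-carboxylate
Conditions: 37% aq. HCHO, KHCO3 (0.2 equiv), THF, 0 → 25 °C
Reagents that add atoms: formaldehyde, C=O
Why: Aldol addition of the β-keto ester to formaldehyde at C4, its only acidic C–H (C2 is vinylic), creates the quaternary carbon; formaldehyde should enter on the H5 face, but the configuration is irrelevant because both carbon substituents end as CH2OH.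

Step 5
Reactants: 10 methyl 5-[2-(benzyloxy)ethyl]-1-(hydroxymethyl)-4a-methyl-2-oxo-1,2,4a,5,6,8a-hexahydronaphthalene-1-carboxylate
Product: 11 methyl 5-[2-(benzyloxy)ethyl]-1-(hydroxymethyl)-4a-methyl-2-oxo-1,2,3,4,4a,5,6,8a-octahydronaphthalene-1-carboxylate
Conditions: [(Ph3P)CuH]6 (0.5 equiv), PhH, H2O (2 equiv), 25 °C
Reagents that add atoms: none
Why: Copper hydride conjugate reduction delivers hydride to C1 of the enone only; the isolated C6=C7 alkene, the ester and the hydroxyl are untouched and no stereocentre is formed.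

Step 6
Reactants: 11 methyl 5-[2-(benzyloxy)ethyl]-1-(hydroxymethyl)-4a-methyl-2-oxo-1,2,3,4,4a,5,6,8a-octahydronaphthalene-1-carboxylate
Product: 13 ring A triol with 3-OH and 4,4-bis(hydroxymethyl) and with the C6=C7 alkene and the 9-[2-(benzyloxy)ethyl] chain in ring B, via hydroxy ester 12 (not isolated)
Conditions: (S)-2-methyl-CBS-oxazaborolidine (0.3 equiv), catecholborane, PhMe, −78 → −40 °C; then LiAlH4, THF, 0 → 25 °C
Reagents that add atoms: none
Why: Corey–Bakshi–Shibata reduction in which the quaternary C4 is the large and C2H2 the small substituent, so the (S)-catalyst should give the 3R alcohol by reagent control; LiAlH4 then reduces the ester, after which C4 carries two CH2OH groups.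

Step 7
Reactants: 13 ring A triol with the C6=C7 alkene
Product: 15 ring A triol with the C6=C7–C8=O enone in ring B, via allylic alcohol 14 (not isolated)
Conditions: SeO2 (0.5 equiv), t-BuOOH, CH2Cl2, 25 °C; then MnO2
Reagents that add atoms: tert-butyl hydroperoxide, CC(C)(C)OO
Why: Selenium dioxide allylic oxidation (ene reaction, then [2,3]-shift) should hydroxylate the C8 methylene, because the other allylic position C5 is a methine between two quaternary carbons; MnO2 then oxidises only the allylic alcohol.

Step 8
Reactants: 15 ring A triol with the C6=C7–C8=O enone in ring B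
Product: 16 ring A triol with the C8 ketone and the 9-(2-hydroxyethyl) chain
Conditions: H2 (1 atm), 10% Pd/C, EtOH, 25 °C
Reagents that add atoms: none
Why: Heterogeneous hydrogenation saturates the enone alkene and hydrogenolyses the benzyl ether in one pass; the ketone is inert, no stereocentre is created and C9 is not touched under neutral conditions.

Step 9
Reactants: 16 ring A triol with the C8 ketone and the 9-(2-hydroxyethyl) chain
Product: 17 ring A triol with the C8 exocyclic methylene and the 9-(2-hydroxyethyl) chain
Conditions: Zn, CH2Br2, TiCl4 (excess), THF/CH2Cl2, 0 → 25 °C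
Reagents that add atoms: dibromomethane, BrCBr
Why: Takai–Lombardo methylenation converts the hindered ketone into the exocyclic alkene under non-basic conditions, so the enolisable C9 centre keeps its configuration; the hydroxyls only consume reagent.

Step 10
Reactants: 17 ring A triol with the C8 exocyclic methylene and the 9-(2-hydroxyethyl) chain
Product: 18 the corresponding C12 iodide
Conditions: I2, PPh3, imidazole, THF/MeCN, 0 °C
Reagents that add atoms: iodine, II
Why: Appel-type iodination through the alkoxyphosphonium ion; only the unhindered primary C12 hydroxyl can be displaced in an SN2 step, the two neopentyl primary and the hindered secondary hydroxyls are returned on work-up.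

Step 11
Reactants: 18 the C12 iodide; 19 3-bromofuran-2(5H)-one
Product: 20 3-{2-[(1R,4aR,6R,8aS)-6-hydroxy-5,5-bis(hydroxymethyl)-8a-methyl-2-methylidenedecahydronaphthalen-1-yl]ethyl}furan-2(5H)-one
Conditions: NiBr2(dme) (10 mol %), 4,4′-di-tert-butyl-2,2′-bipyridine, Zn, NaI, DMA, 25 °C
Reagents that add atoms: none
Why: Nickel-catalysed reductive cross-electrophile coupling joins the primary alkyl iodide to the alkenyl bromide (C12–C13) and tolerates free hydroxyls and the 1,1-disubstituted alkene; no stereocentre is involved.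

**Compound list**

1 | 3-(benzyloxy)propanal | O=CCCOCc1ccccc1 | starting material
2 | 2-(triphenylphosphoranylidene)propanal | CC(C=O)=P(c1ccccc1)(c1ccccc1)c1ccccc1 | starting material
3 | (2E)-5-(benzyloxy)-2-methylpent-2-enal | O=C/C(C)=C/CCOCc1ccccc1 | intermediate
4 | (1E)-buta-1,3-dien-1-yl acetate | CC(=O)O/C=C/C=C | starting material
5 | (1R,5S,6S)-5-[2-(benzyloxy)ethyl]-6-formyl-6-methylcyclohex-2-en-1-yl acetate (acetoxy cis to formyl, side chain cis to methyl) | C1C=C[C@@H](OC(C)=O)[C@@](C)(C=O)[C@@H]1CCOCc1ccccc1 | intermediate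
6 | methyl 3-oxobutanoate (methyl acetoacetate) | COC(=O)CC(C)=O | starting material
7 | aldol adduct: methyl 5-hydroxy-3-oxopentanoate carrying at C5 the 2-acetoxy-6-[2-(benzyloxy)ethyl]-1-methylcyclohex-3-en-1-yl group (ring configured as in 5, carbinol epimers) | C1C=C[C@@H](OC(C)=O)[C@@](C)(C(O)CC(=O)CC(=O)OC)[C@@H]1CCOCc1ccccc1 | intermediate (not isolated)
8 | cyclised aldol: methyl 5-[2-(benzyloxy)ethyl]-4-hydroxy-4a-methyl-2-oxo-1,2,3,4,4a,5,6,8a-octahydronaphthalene-1-carboxylate (cis-fused, carbinol epimers) | C1C=C[C@H]2[C@H](C(=O)OC)C(=O)CC(O)[C@@]2(C)[C@@H]1CCOCc1ccccc1 | intermediate (not isolated)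
9 | methyl 5-[2-(benzyloxy)ethyl]-4a-methyl-2-oxo-1,2,4a,5,6,8a-hexahydronaphthalene-1-carboxylate (cis-fused; 4a-methyl, 8a-H and the C5 chain on one face; in equilibrium with its enol) | C1C=C[C@H]2[C@H](C(=O)OC)C(=O)C=C[C@@]2(C)[C@@H]1CCOCc1ccccc1 | intermediate
10 | methyl 5-[2-(benzyloxy)ethyl]-1-(hydroxymethyl)-4a-methyl-2-oxo-1,2,4a,5,6,8a-hexahydronaphthalene-1-carboxylate (cis-fused) | C1C=C[C@H]2[C@@](CO)(C(=O)OC)C(=O)C=C[C@@]2(C)[C@@H]1CCOCc1ccccc1 | intermediate
11 | methyl 5-[2-(benzyloxy)ethyl]-1-(hydroxymethyl)-4a-methyl-2-oxo-1,2,3,4,4a,5,6,8a-octahydronaphthalene-1-carboxylate (cis-fused) | C1C=C[C@H]2[C@@](CO)(C(=O)OC)C(=O)CC[C@@]2(C)[C@@H]1CCOCc1ccccc1 | intermediate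
12 | hydroxy ester: methyl 5-[2-(benzyloxy)ethyl]-2-hydroxy-1-(hydroxymethyl)-4a-methyl-1,2,3,4,4a,5,6,8a-octahydronaphthalene-1-carboxylate (3R in labdane numbering) | C1C=C[C@H]2[C@@](CO)(C(=O)OC)[C@H](O)CC[C@@]2(C)[C@@H]1CCOCc1ccccc1 | intermediate (not isolated)
13 | triol: {5-[2-(benzyloxy)ethyl]-2-hydroxy-4a-methyl-1,2,3,4,4a,5,6,8a-octahydronaphthalene-1,1-diyl}dimethanol (cis-fused, 3R) | C1C=C[C@H]2C(CO)(CO)[C@H](O)CC[C@@]2(C)[C@@H]1CCOCc1ccccc1 | intermediate
14 | allylic alcohol: triol 13 with an added hydroxyl at C8 (C8 epimers) | OC1C=C[C@H]2C(CO)(CO)[C@H](O)CC[C@@]2(C)[C@@H]1CCOCc1ccccc1 | intermediate (not isolated)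
15 | enone triol: 1-[2-(benzyloxy)ethyl]-6-hydroxy-5,5-bis(hydroxymethyl)-8a-methyl-4a,5,6,7,8,8a-hexahydronaphthalen-2(1H)-one (cis-fused) | O=C1C=C[C@H]2C(CO)(CO)[C@H](O)CC[C@@]2(C)[C@@H]1CCOCc1ccccc1 | intermediate
16 | keto tetraol: 6-hydroxy-1-(2-hydroxyethyl)-5,5-bis(hydroxymethyl)-8a-methyloctahydronaphthalen-2(1H)-one (cis-fused) | O=C1CC[C@H]2C(CO)(CO)[C@H](O)CC[C@@]2(C)[C@@H]1CCO | intermediate
17 | tetraol: [6-hydroxy-1-(2-hydroxyethyl)-8a-methyl-2-methylidenedecahydronaphthalene-5,5-diyl]dimethanol (cis-fused) | C=C1CC[C@H]2C(CO)(CO)[C@H](O)CC[C@@]2(C)[C@@H]1CCO | intermediate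
18 | iodide: [6-hydroxy-1-(2-iodoethyl)-8a-methyl-2-methylidenedecahydronaphthalene-5,5-diyl]dimethanol (cis-fused) | C=C1CC[C@H]2C(CO)(CO)[C@H](O)CC[C@@]2(C)[C@@H]1CCI | intermediate
19 | 3-bromofuran-2(5H)-one | O=C1OCC=C1Br | starting material
20 | 3-{2-[(1R,4aR,6R,8aS)-6-hydroxy-5,5-bis(hydroxymethyl)-8a-methyl-2-methylidenedecahydronaphthalen-1-yl]ethyl}furan-2(5H)-one | C=C1CC[C@H]2C(CO)(CO)[C@H](O)CC[C@@]2(C)[C@@H]1CCC1=CCOC1=O | target

**Count and risks**

Total step count: 11. Longest linear sequence: 11 steps (1 to 20).

Steps most likely to fail: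

Step 3. The aldol adduct may revert (retro-aldol) or lose its acetyl group to the new alkoxide before palladium closes the ring, and the allyl complex may lose a β-hydride to give a cyclohexadiene. Fallback from 5 back to 9: the bis(trimethylsilyl) dienol ether of 6 (1-methoxy-1,3-bis(trimethylsilyloxy)buta-1,3-diene) is added to 5 with BF3·OEt2 in CH2Cl2 at −78 °C in a vinylogous Mukaiyama aldol addition, and the carbinol is capped with Et3SiCl and imidazole to give the silyl-protected aldol ester F1. With no free alkoxide present, Pd(PPh3)4 and Cs2CO3 in THF close ring A by the same allylic alkylation to give the bicyclic silyl ether F2. DBU then eliminates triethylsilanol to give 9.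

Step 2. The cycloaddition of the trisubstituted enal may be sluggish and facial or endo selectivity may erode. Fallback from 3 back to 9, with auxiliary control in place of catalyst control: (E)-1-(trimethylsilyloxy)buta-1,3-diene is cleaved with MeLi and the lithium dienolate is O-acylated with (S)-2-methoxy-2-phenylacetyl chloride to give the chiral diene ester F3. Its BF3·OEt2-promoted Diels–Alder reaction with 3, in which the phenyl ring of the auxiliary screens one diene face, should give the O-methylmandelate analogue of 5, F4 (the antipodal acid is used if the sense is opposite). F4 is taken through the conditions of step 3 with the mandelate as the allylic leaving group and rejoins the route at 9.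

Step 11. The electron-poor bromobutenolide may be reduced or dimerised and the iodide protodehalogenated under the reducing nickel conditions. Fallback from 18 back to 20: the lithium enolate of 3-(phenylsulfanyl)oxolan-2-one (excess, THF/DMPU, −78 → 0 °C) is alkylated with 18 to give the α-alkyl-α-phenylsulfanyl lactone F5. NaIO4 in aqueous methanol gives the sulfoxide F6, and thermal syn-elimination (PhMe, 110 °C, CaCO3) gives 20; any exocyclic alkylidene isomer is moved into the ring with DBU.

**Further compounds**

F1 | step 3 | methyl 3-oxo-5-(triethylsilyloxy)pentanoate carrying at C5 the 2-acetoxy-6-[2-(benzyloxy)ethyl]-1-methylcyclohex-3-en-1-yl group (ring as in 5, carbinol epimers) | C1C=C[C@@H](OC(C)=O)[C@@](C)(C(O[Si](CC)(CC)CC)CC(=O)CC(=O)OC)[C@@H]1CCOCc1ccccc1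
F2 | step 3 | methyl 5-[2-(benzyloxy)ethyl]-4a-methyl-2-oxo-4-(triethylsilyloxy)-1,2,3,4,4a,5,6,8a-octahydronaphthalene-1-carboxylate (cis-fused) | C1C=C[C@H]2[C@H](C(=O)OC)C(=O)CC(O[Si](CC)(CC)CC)[C@@]2(C)[C@@H]1CCOCc1ccccc1
F3 | step 2 | (1E)-buta-1,3-dien-1-yl (2S)-2-methoxy-2-phenylacetate | CO[C@H](C(=O)O/C=C/C=C)c1ccccc1
F4 | step 2 | 5-[2-(benzyloxy)ethyl]-6-formyl-6-methylcyclohex-2-en-1-yl (2S)-2-methoxy-2-phenylacetate (ring configured as in 5) | C1C=C[C@@H](OC(=O)[C@@H](OC)c2ccccc2)[C@@](C)(C=O)[C@@H]1CCOCc1ccccc1
F5 | step 11 | 3-(phenylsulfanyl)oxolan-2-one alkylated at C3 with the side chain of 18 (C3 epimers) | C=C1CC[C@H]2C(CO)(CO)[C@H](O)CC[C@@]2(C)[C@@H]1CCC1(Sc2ccccc2)CCOC1=O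
F6 | step 11 | the sulfoxide of F5 | C=C1CC[C@H]2C(CO)(CO)[C@H](O)CC[C@@]2(C)[C@@H]1CCC1(S(=O)c2ccccc2)CCOC1=O
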